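The pitfall I watched for was reading a flat curve as a balance among dissolved species, whose percentages do not move with the charge.

| flask | substrate | remark | time |
|---|---|---|---|
| ochre | 0.53 M | the very flask that is asked about, followed so far |  |
| green | 1.1 M | run made earlier |  |
| flask | 0.53 M |  | 12 d |

| run | time / d | isomer of the product / % | target / % |
|---|---|---|---|
| ochre | 1.04 | 23.5 | 63.7 |
| ochre | 2.08 | 23.3 | 65.3 |
| ochre | 3.00 | 23.3 | 66.0 |
| ochre | 4.00 | 23.2 | 64.8 |
| ochre | 5.00 | 22.5 | 65.5 |
| ochre | 6.00 | 23.5 | 64.9 |
| green | 2.08 | 11.0 | 82.6 |
| green | 4.00 | 10.8 | 83.6 |
| green | 6.00 | 10.4 | 83.8 |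
| green | 8.00 | 11.5 | 83.3 |
| green | 10.0 | 11.0 | 84.0 |
| green | 12.0 | 11.0 | 82.8 |

(readings scatter by 0.5 percentage points)

1. ratio of isomer of the product to target at 3.0 min
2. ratio of isomer of the product to target at 12 d
3. which of isomer of the product and target there is more of at 12 d

- a reading or a percentage of target counts all its forms, free or not

Had ochre stopped? Its isomer of the product read 23.5% at 1.04 d and 23.5% at 6.00 d, and green, with twice the charge, stayed flat out to 12.0 d. So I carried ochre's late readings forward to 12 d.

Why, then, did the percentages differ between the runs? Ochre's reading of 23.2% over green's of 11.0% is 2.11, and green's charge over ochre's is 2.08, so these readings put isomer of the product at nearly the same molar concentration in the two runs: 0.123 M in ochre and 0.121 M in green. I called this the standing isomer level, the molar concentration of isomer of the product once a run is flat.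

What ratio follows? Over ochre's charge, green's level gives 22.8%, and against the last target reading, 64.9%, that makes 0.352, with target ahead. I read that as thermodynamic control. Ochre's first reading came 499 times later than 3.0 min, the early time asked about, so I took that time as kinetic control and offered no number for it.

The forecast, working from ochre's own readings, gave 0.357, a little above my 0.352, with target ahead, and 0.7 at 3.0 min as a wide guess: “Fixed solution concentrations independent of charge suggest a saturated equilibrium”.

The flask gave 0.352 at 12 d, with target at 65.5%, crystals counted in, and isomer of the product at 23.0%.

    crystals ⇌ target, rate k1*(cs1 - [target]) while solid is left; crystals form when [target] > cs1 (solubility = 0.150 M, k = 0.631 h⁻¹)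
    target ⇌ isomer of the product (k = 0.139 h⁻¹)
    substrate ⇌ target (K = 2.47, k = 0.195 h⁻¹)
    substrate ⇌ isomer of the product (K = 2.01, k = 0.0726 h⁻¹)

At 3.0 min the flask gave 0.375, close to 0.372, the rate constant of the path from substrate to isomer of the product over that of the path from substrate to target. Crystals in the flask stood at 37.2% at 12 d. A neighbour flask, the same but charged with 2.1 M of substrate, was also run: the level divided by that charge gives 5.76% of isomer of the product, and at 12.0 d that neighbour stood at 5.81%.

The earlier runs and the new flask were computed with constants of no real substance; scatter was added.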